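**Retrosynthetic overview**

1. Target ⇒ (−)-olivil: the acetate is put on last, onto the only primary alcohol.
2. (−)-Olivil ⇒ carinol, the open-chain (2S,3S) 8'-hydroxy lignan triol. The oxolane is the only ring that is built (both benzene rings are bought) and is cut at O–C7. Forward, ring A is dehydrogenated to a p-quinone methide that the 9'-OH captures, which also sets C7.
3. Carinol ⇒ doubly benzylated malic acid dioxolanone: the C7'–C8' bond comes from alkylation of a dioxolanone enolate with retention (sets C8'), followed by LiAlH4.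
4. ⇒ diisopropyl (S)-malate + 4-(benzyloxy)-3-methoxybenzyl bromide (used twice): the C7–C8 bond comes from anti alkylation of the malate alkoxide–enolate (sets C8).

Assumption: the ring-closing event of the presumed biosynthesis is taken to be oxidation of the p-hydroxybenzylic C7 of a carinol-type 8'-hydroxy lignan to a p-quinone methide and its capture by the 9'-OH (as in the ring closures of pinoresinol), followed by 9-O-acetylation.

Locants used: ring A–C7–C8(–C9)–C8'(–C9')–C7'–ring B; C9 carries the acetate and C8' the tertiary OH.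

**Route**

Step 1
Reactants: 1 4-(benzyloxy)-3-methoxybenzyl alcohol
Product: 2 4-(benzyloxy)-3-methoxybenzyl bromide
Conditions: PBr3 (0.4 equiv), Et2O, 0 °C, 1 h
Reagents that add atoms: phosphorus tribromide, BrP(Br)Br
Why: Bromodehydroxylation of an electron-rich benzylic alcohol with PBr3 (SN2 on the phosphite ester) is fast and clean at 0 °C, and no stereocenter is formed.

Step 2
Reactants: 3 diisopropyl (S)-malate; 2 4-(benzyloxy)-3-methoxybenzyl bromide
Product: 5 diisopropyl (2S,3R)-3-[4-(benzyloxy)-3-methoxybenzyl]-2-hydroxybutanedioate, via dilithium alkoxide enolate 4 (not isolated)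
Conditions: LiN(SiMe3)2 (2.1 equiv), THF, −78 → −20 °C; then 2, −78 → 0 °C; 1 M HCl
Reagents that add atoms: none
Why: Fráter–Seebach alkylation of the lithium-chelated alkoxide–enolate of a malate diester, in which the bromide adds to the enolate face anti to the C2 ester group and so sets C3 as R (anti, about 9:1, minor isomer removed by chromatography) while C2 is untouched.

Step 3
Reactants: 5 diisopropyl (2S,3R)-3-[4-(benzyloxy)-3-methoxybenzyl]-2-hydroxybutanedioate
Product: 6 (2S,3R)-3-[4-(benzyloxy)-3-methoxybenzyl]-2-hydroxybutanedioic acid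
Conditions: KOH (4 equiv), H2O–1,4-dioxane, rt → 50 °C; then 2 M HCl to pH 1
Reagents that add atoms: potassium hydroxide, [K+].[OH-]
Why: Saponification of both isopropyl esters by hydroxide (acyl-oxygen ester hydrolysis) leaves both stereocenters alone because the carboxylates formed are not enolised by aqueous base, and no new stereocenter is formed.

Step 4
Reactants: 6 (2S,3R)-3-[4-(benzyloxy)-3-methoxybenzyl]-2-hydroxybutanedioic acid
Product: 7 (2R)-3-[4-(benzyloxy)-3-methoxyphenyl]-2-[(2S,4S)-2-tert-butyl-5-oxo-1,3-dioxolan-4-yl]propanoic acid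
Conditions: t-BuCHO, TsOH·H2O (cat.), H2SO4 (cat.), pentane, reflux, Dean–Stark; recrystallise
Reagents that add atoms: pivalaldehyde, CC(C)(C)C=O
Why: Acid-catalysed acetalisation of the α-hydroxy acid (Seebach dioxolanone formation) closes the five-membered dioxolanone in preference to the six-membered dioxanone and, under equilibrating conditions, places tert-butyl cis to the side chain, which sets the acetal carbon as S (cis isomer purified by crystallisation).

Step 5
Reactants: 7 (2R)-3-[4-(benzyloxy)-3-methoxyphenyl]-2-[(2S,4S)-2-tert-butyl-5-oxo-1,3-dioxolan-4-yl]propanoic acid; 2 4-(benzyloxy)-3-methoxybenzyl bromide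
Product: 9 (2R)-3-[4-(benzyloxy)-3-methoxyphenyl]-2-{(2S,4S)-4-[4-(benzyloxy)-3-methoxybenzyl]-2-tert-butyl-5-oxo-1,3-dioxolan-4-yl}propanoic acid, via dilithium carboxylate enolate 8 (not isolated)
Conditions: LiN(SiMe3)2 (2.2 equiv), THF, −78 °C; then 2 (1.2 equiv), −78 → −20 °C; 1 M HCl
Reagents that add atoms: none
Why: Seebach self-regeneration of stereocenters, in which the planar dioxolanone enolate is benzylated on the face anti to tert-butyl, so the benzyl group takes the place of the former hydrogen with retention and the quaternary carbinol carbon (later C8') is set as S.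

Step 6
Reactants: 9 (2R)-3-[4-(benzyloxy)-3-methoxyphenyl]-2-{(2S,4S)-4-[4-(benzyloxy)-3-methoxybenzyl]-2-tert-butyl-5-oxo-1,3-dioxolan-4-yl}propanoic acid
Product: 10 (2S,3S)-2,3-bis[4-(benzyloxy)-3-methoxybenzyl]butane-1,2,4-triol
Conditions: LiAlH4 (5 equiv), THF, 0 °C → reflux; H2O/aq. NaOH work-up
Reagents that add atoms: none
Why: Hydride reduction with LiAlH4 converts the carboxylic acid and the dioxolanone carbonyl into primary alcohols and frees the tertiary hydroxyl as the acetal collapses, and neither stereocenter can epimerise because the quaternary carbon has no hydrogen and the other sits next to a carboxylate.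

Step 7
Reactants: 10 (2S,3S)-2,3-bis[4-(benzyloxy)-3-methoxybenzyl]butane-1,2,4-triol
Product: 11 carinol [(2S,3S)-2,3-bis(4-hydroxy-3-methoxybenzyl)butane-1,2,4-triol]
Conditions: H2 (1 atm), Pd/C (10 wt% palladium on carbon), EtOAc–MeOH, rt
Reagents that add atoms: none
Why: Catalytic hydrogenolysis of the two aryl benzyl ethers is selective because the molecule holds no other benzylic C–O bond, and no stereocenter is touched.

Step 8
Reactants: 11 carinol [(2S,3S)-2,3-bis(4-hydroxy-3-methoxybenzyl)butane-1,2,4-triol]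
Product: 13 (−)-olivil [(3S,4R,5S)-5-(4-hydroxy-3-methoxyphenyl)-3-(4-hydroxy-3-methoxybenzyl)-4-(hydroxymethyl)oxolan-3-ol], via ring A p-quinone methide 12 (not isolated)
Conditions: DDQ (1.0 equiv, slow addition), NaHCO3 (solid), MeCN (0.01 M), −20 → 0 °C; aq. Na2S2O4/NaHCO3 wash
Reagents that add atoms: none
Why: Proposed new method: site-selective dehydrogenation of one of two p-hydroxybenzyl CH2 groups by DDQ, reasoned from a benzylic-cation-like hydride-abstraction transition state that is slowed at C7' by the σ-withdrawing β-hydroxyl on the fully substituted, neopentyl-type C8' but not at the ordinary C7; the ring A quinone methide is then captured 5-exo by the 9'-OH (the 8'-OH and 9-OH could only give oxetanes) with the aryl group trans to the C8 hydroxymethyl in the A1,3-strain-minimised transition state, which sets C7 as S, while NaHCO3 keeps the medium non-acidic so that the benzylic ether is not re-ionised toward the cyclolignan; the closest known reaction type is DDQ dehydrogenation of p-alkylphenols to p-quinone methides with alcohol capture (oxa-1,6-addition), the same event that closes the rings of furanoid lignans in nature.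

Step 9
Reactants: 13 (−)-olivil [(3S,4R,5S)-5-(4-hydroxy-3-methoxyphenyl)-3-(4-hydroxy-3-methoxybenzyl)-4-(hydroxymethyl)oxolan-3-ol]
Product: 14 olivil monoacetate {[(2S,3R,4S)-4-hydroxy-2-(4-hydroxy-3-methoxyphenyl)-4-(4-hydroxy-3-methoxybenzyl)oxolan-3-yl]methyl acetate}
Conditions: immobilised Candida antarctica lipase B (Novozym 435), vinyl acetate (5 equiv), THF, 40 °C
Reagents that add atoms: vinyl acetate, C=COC(C)=O
Why: Lipase-catalysed transesterification acylates only the single primary alcohol, since phenols and the tertiary alcohol are not accepted by the serine hydrolase and tautomerisation of the vinyl alcohol leaving group makes the acyl transfer irreversible, so no stereocenter is affected.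

**Compound list**

1 | 4-(benzyloxy)-3-methoxybenzyl alcohol | COc1cc(CO)ccc1OCc1ccccc1 | starting material
2 | 4-(benzyloxy)-3-methoxybenzyl bromide | COc1cc(CBr)ccc1OCc1ccccc1 | intermediate
3 | diisopropyl (S)-malate | CC(C)OC(=O)C[C@H](O)C(=O)OC(C)C | starting material
4 | dilithium alkoxide enolate of 3 (C2 S) | CC(C)OC(=O)[C@@H]([O-])C=C([O-])OC(C)C.[Li+].[Li+] | intermediate
5 | diisopropyl (2S,3R)-3-[4-(benzyloxy)-3-methoxybenzyl]-2-hydroxybutanedioate | CC(C)OC(=O)[C@@H](O)[C@@H](Cc1ccc(OCc2ccccc2)c(OC)c1)C(=O)OC(C)C | intermediate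
6 | (2S,3R)-3-[4-(benzyloxy)-3-methoxybenzyl]-2-hydroxybutanedioic acid | OC(=O)[C@@H](O)[C@@H](Cc1ccc(OCc2ccccc2)c(OC)c1)C(=O)O | intermediate
7 | (2R)-3-[4-(benzyloxy)-3-methoxyphenyl]-2-[(2S,4S)-2-tert-butyl-5-oxo-1,3-dioxolan-4-yl]propanoic acid (tert-butyl cis to the side chain) | CC(C)(C)[C@@H]1OC(=O)[C@H]([C@@H](Cc2ccc(OCc3ccccc3)c(OC)c2)C(=O)O)O1 | intermediate
8 | dilithium carboxylate enolate of 7 | CC(C)(C)[C@@H]1OC([O-])=C([C@@H](Cc2ccc(OCc3ccccc3)c(OC)c2)C(=O)[O-])O1.[Li+].[Li+] | intermediate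
9 | (2R)-3-[4-(benzyloxy)-3-methoxyphenyl]-2-{(2S,4S)-4-[4-(benzyloxy)-3-methoxybenzyl]-2-tert-butyl-5-oxo-1,3-dioxolan-4-yl}propanoic acid | CC(C)(C)[C@@H]1OC(=O)[C@](Cc2ccc(OCc3ccccc3)c(OC)c2)([C@@H](Cc2ccc(OCc3ccccc3)c(OC)c2)C(=O)O)O1 | intermediate
10 | (2S,3S)-2,3-bis[4-(benzyloxy)-3-methoxybenzyl]butane-1,2,4-triol | OC[C@](O)(Cc1ccc(OCc2ccccc2)c(OC)c1)[C@H](CO)Cc1ccc(OCc2ccccc2)c(OC)c1 | intermediate
11 | carinol, (2S,3S)-2,3-bis(4-hydroxy-3-methoxybenzyl)butane-1,2,4-triol | OC[C@](O)(Cc1ccc(O)c(OC)c1)[C@H](CO)Cc1ccc(O)c(OC)c1 | intermediate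
12 | ring A p-quinone methide of 11, 4-[(2S,3S)-3,4-dihydroxy-3-(4-hydroxy-3-methoxybenzyl)-2-(hydroxymethyl)butylidene]-2-methoxycyclohexa-2,5-dien-1-one (alkene geometry not defined) | OC[C@](O)(Cc1ccc(O)c(OC)c1)[C@H](CO)C=C1C=CC(=O)C(OC)=C1 | intermediate
13 | (−)-olivil, (3S,4R,5S)-5-(4-hydroxy-3-methoxyphenyl)-3-(4-hydroxy-3-methoxybenzyl)-4-(hydroxymethyl)oxolan-3-ol | COc1cc(C[C@@]2(O)CO[C@H](c3ccc(O)c(OC)c3)[C@H]2CO)ccc1O | intermediate
14 | olivil monoacetate, [(2S,3R,4S)-4-hydroxy-2-(4-hydroxy-3-methoxyphenyl)-4-(4-hydroxy-3-methoxybenzyl)oxolan-3-yl]methyl acetate | COc1cc(C[C@@]2(O)CO[C@H](c3ccc(O)c(OC)c3)[C@H]2COC(C)=O)ccc1O | target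

**Step count**

Total steps: 9. Longest linear sequence: 9 (steps 1 to 9; bromide 2 from step 1 is used in steps 2 and 5).

**Three steps most likely to fail**

Step 8. The risks are incomplete site selectivity between C7 and C7' (C7' oxidation would give the regioisomeric oxolane through the 9-OH), over-oxidation of the product, and Friedel–Crafts closure to the cyclolignan. The fallback differentiates the two phenols so that only ring A can form a quinone methide; it sets out from 7 and comes back at 13. Hydrogenolysis of 7 (H2, Pd/C, EtOAc) frees the ring A phenol and gives (2R)-2-[(2S,4S)-2-tert-butyl-5-oxo-1,3-dioxolan-4-yl]-3-(4-hydroxy-3-methoxyphenyl)propanoic acid F1. Its trilithium salt (LiN(SiMe3)2, 3.2 equiv, THF, −78 °C) is C-benzylated by 2 anti to tert-butyl to give (2R)-2-{(2S,4S)-4-[4-(benzyloxy)-3-methoxybenzyl]-2-tert-butyl-5-oxo-1,3-dioxolan-4-yl}-3-(4-hydroxy-3-methoxyphenyl)propanoic acid F2. LiAlH4 in THF then gives (2S,3S)-2-[4-(benzyloxy)-3-methoxybenzyl]-3-(4-hydroxy-3-methoxybenzyl)butane-1,2,4-triol F3. DDQ (1.0 equiv, NaHCO3, MeCN) can now dehydrogenate only the free-phenol ring A, giving 4-{(2S,3S)-3-[4-(benzyloxy)-3-methoxybenzyl]-3,4-dihydroxy-2-(hydroxymethyl)butylidene}-2-methoxycyclohexa-2,5-dien-1-one F4, which closes to (3S,4R,5S)-3-[4-(benzyloxy)-3-methoxybenzyl]-5-(4-hydroxy-3-methoxyphenyl)-4-(hydroxymethyl)oxolan-3-ol F5. A short hydrogenolysis (H2, Pd/C, EtOAc) removes the remaining benzyl ether and gives 13. This costs one step more than the main route.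

Step 5. The risk is that the SN2 benzylation has to build a quaternary carbon next to a branched side chain. The fallback replaces alkylation by aldol addition and reductive deoxygenation; it sets out from 7 and comes back at 11. Dianion 8, made from 7 as in step 5, is added at −78 °C to commercial 4-(benzyloxy)-3-methoxybenzaldehyde (COc1cc(C=O)ccc1OCc1ccccc1), a smaller and more reactive electrophile that also enters anti to tert-butyl, to give (2R)-3-[4-(benzyloxy)-3-methoxyphenyl]-2-{(2S,4R)-4-[[4-(benzyloxy)-3-methoxyphenyl](hydroxy)methyl]-2-tert-butyl-5-oxo-1,3-dioxolan-4-yl}propanoic acid F6 (both carbinol epimers are usable). LiAlH4 in THF gives (2S,3S)-1-[4-(benzyloxy)-3-methoxyphenyl]-3-[4-(benzyloxy)-3-methoxybenzyl]-2-(hydroxymethyl)butane-1,2,4-triol F7. Hydrogenolysis in EtOAc–AcOH (H2, Pd/C) cleaves both benzyl ethers and the p-hydroxybenzylic C7'–OH and gives 11.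

Step 9. The risk is that the lipase is slow on a primary alcohol flanked by a quaternary carbon and an aryl-bearing carbon. The fallback is peracetylation followed by selective aminolysis; it sets out from 13 and comes back at 14. Ac2O in pyridine (0 °C → rt) acetylates the primary alcohol and both phenols but not the tertiary alcohol, giving [(2S,3R,4S)-2-(4-acetoxy-3-methoxyphenyl)-4-(4-acetoxy-3-methoxybenzyl)-4-hydroxyoxolan-3-yl]methyl acetate F8. Pyrrolidine (2.1 equiv, CH2Cl2, 0 °C) then cleaves only the two aryl acetates and gives 14.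

**Further compounds**

F1 | step 8 | (2R)-2-[(2S,4S)-2-tert-butyl-5-oxo-1,3-dioxolan-4-yl]-3-(4-hydroxy-3-methoxyphenyl)propanoic acid | CC(C)(C)[C@@H]1OC(=O)[C@H]([C@@H](Cc2ccc(O)c(OC)c2)C(=O)O)O1
F2 | step 8 | (2R)-2-{(2S,4S)-4-[4-(benzyloxy)-3-methoxybenzyl]-2-tert-butyl-5-oxo-1,3-dioxolan-4-yl}-3-(4-hydroxy-3-methoxyphenyl)propanoic acid | CC(C)(C)[C@@H]1OC(=O)[C@](Cc2ccc(OCc3ccccc3)c(OC)c2)([C@@H](Cc2ccc(O)c(OC)c2)C(=O)O)O1
F3 | step 8 | (2S,3S)-2-[4-(benzyloxy)-3-methoxybenzyl]-3-(4-hydroxy-3-methoxybenzyl)butane-1,2,4-triol | OC[C@](O)(Cc1ccc(OCc2ccccc2)c(OC)c1)[C@H](CO)Cc1ccc(O)c(OC)c1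
F4 | step 8 | 4-{(2S,3S)-3-[4-(benzyloxy)-3-methoxybenzyl]-3,4-dihydroxy-2-(hydroxymethyl)butylidene}-2-methoxycyclohexa-2,5-dien-1-one | OC[C@](O)(Cc1ccc(OCc2ccccc2)c(OC)c1)[C@H](CO)C=C1C=CC(=O)C(OC)=C1
F5 | step 8 | (3S,4R,5S)-3-[4-(benzyloxy)-3-methoxybenzyl]-5-(4-hydroxy-3-methoxyphenyl)-4-(hydroxymethyl)oxolan-3-ol | COc1cc(C[C@@]2(O)CO[C@H](c3ccc(O)c(OC)c3)[C@H]2CO)ccc1OCc1ccccc1
F6 | step 5 | (2R)-3-[4-(benzyloxy)-3-methoxyphenyl]-2-{(2S,4R)-4-[[4-(benzyloxy)-3-methoxyphenyl](hydroxy)methyl]-2-tert-butyl-5-oxo-1,3-dioxolan-4-yl}propanoic acid (carbinol epimers) | CC(C)(C)[C@@H]1OC(=O)[C@](C(O)c2ccc(OCc3ccccc3)c(OC)c2)([C@@H](Cc2ccc(OCc3ccccc3)c(OC)c2)C(=O)O)O1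
F7 | step 5 | (2S,3S)-1-[4-(benzyloxy)-3-methoxyphenyl]-3-[4-(benzyloxy)-3-methoxybenzyl]-2-(hydroxymethyl)butane-1,2,4-triol (C1 epimers) | OC[C@](O)(C(O)c1ccc(OCc2ccccc2)c(OC)c1)[C@H](CO)Cc1ccc(OCc2ccccc2)c(OC)c1
F8 | step 9 | [(2S,3R,4S)-2-(4-acetoxy-3-methoxyphenyl)-4-(4-acetoxy-3-methoxybenzyl)-4-hydroxyoxolan-3-yl]methyl acetate | COc1cc(C[C@@]2(O)CO[C@H](c3ccc(OC(C)=O)c(OC)c3)[C@H]2COC(C)=O)ccc1OC(C)=O
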